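Ring B is a cyclohexadienone whose C(CH3)2 ring carbon blocks aromatisation and whose three ring oxygens alternate around it. It is disconnected at the bond between the CH2-bearing ring carbon and its neighbouring carbonyl carbon and at the bond between the future acyl-bearing CH carbon and the adjacent oxygenated carbon. One thermal cyclobutenone–ynol ether annulation forms both bonds and closes ring B with the bridge, the quaternary carbon and all three oxygens in place. Its partners are 3-ethoxy-4,4-dimethylcyclobutenone and the silyl ynol ether of a ring A arylpropyne that is benzoyl-free but carries an iodine, so that the benzoyl group enters later by neutral carbonylative coupling, not by a Fries shift that the prenyl ether would not survive.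

Key step: step 8

Remark: the target has no stereocentre; ring B compounds are drawn as one enol tautomer of a mobile set, and enol ester 24 as one of its possible regioisomers.
Abbreviations: MOM = methoxymethyl; prenyl = 3-methylbut-2-en-1-yl; TIPS = triisopropylsilyl; TMS = trimethylsilyl; NIS = N-iodosuccinimide.

Step 1
Reactants: 1 phloroglucinol
Product: 2 3,5-bis(methoxymethoxy)phenol
Conditions: MOMCl (2.0 equiv), iPr2NEt, DMF, 0 °C → rt; chromatographic separation from mono- and tris-ether
Reagents that add atoms: chloromethyl methyl ether, COCCl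
Why: Williamson-type O-alkylation of the phenoxide by the reactive chloromethyl ether, where two equivalents should make the bis-ether the main component of a separable statistical mixture.

Step 2
Reactants: 2 3,5-bis(methoxymethoxy)phenol; 3 prenyl bromide
Product: 4 1,3-bis(methoxymethoxy)-5-(prenyloxy)benzene
Conditions: K2CO3, acetone, reflux
Reagents that add atoms: none
Why: Williamson ether synthesis on the single remaining phenol, where carbonate in a polar aprotic solvent favours O- over C-alkylation of the doubly etherified ring.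

Step 3
Reactants: 4 1,3-bis(methoxymethoxy)-5-(prenyloxy)benzene; 5 3-bromo-1-(trimethylsilyl)prop-1-yne
Product: 7 (3-{2,6-bis(methoxymethoxy)-4-(prenyloxy)phenyl}prop-1-yn-1-yl)trimethylsilane, via aryllithium 6 (not isolated)
Conditions: nBuLi, THF, 0 °C; then CuBr·SMe2 (10 mol %), 5, –78 °C → rt
Reagents that add atoms: none
Why: Directed ortho-metalation at the only ring position flanked by two MOM ethers (double chelation), then copper-catalysed SN2 alkylation by the propargylic bromide, whose silyl group shields the alkyne terminus against SN2′ attack and masks the acidic alkyne hydrogen.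

Step 4
Reactants: 7 (3-{2,6-bis(methoxymethoxy)-4-(prenyloxy)phenyl}prop-1-yn-1-yl)trimethylsilane
Product: 8 (3-{3-iodo-2,6-bis(methoxymethoxy)-4-(prenyloxy)phenyl}prop-1-yn-1-yl)trimethylsilane
Conditions: NIS (1.0 equiv), MeCN, 0 °C, dark
Reagents that add atoms: N-iodosuccinimide, O=C1CCC(=O)N1I
Why: Acid-free electrophilic aromatic iodination at one of the two equivalent free positions of the trialkoxy-alkyl arene, which should leave MOM ethers, prenyl alkene and alkynylsilane untouched and marks the future benzoyl carbon.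

Step 5
Reactants: 8 (3-{3-iodo-2,6-bis(methoxymethoxy)-4-(prenyloxy)phenyl}prop-1-yn-1-yl)trimethylsilane
Product: 9 3-{3-iodo-2,6-bis(methoxymethoxy)-4-(prenyloxy)phenyl}prop-1-yne
Conditions: K2CO3 (cat.), MeOH, rt
Reagents that add atoms: none
Why: Protodesilylation of the alkynylsilane by methanolysis of the C(sp)–Si bond under mild carbonate catalysis, short enough to avoid propargyl-to-allene isomerisation.

Step 6
Reactants: 9 3-{3-iodo-2,6-bis(methoxymethoxy)-4-(prenyloxy)phenyl}prop-1-yne
Product: 12 triisopropyl[(3-{3-iodo-2,6-bis(methoxymethoxy)-4-(prenyloxy)phenyl}prop-1-yn-1-yl)oxy]silane, via lithium acetylide 10 (not isolated), via lithium ynolate 11 (not isolated)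
Conditions: tBuOOH, LiN(SiMe3)2 (2.3 equiv), THF, –78 → 0 °C; then TIPSOTf, –78 °C
Reagents that add atoms: tert-butyl hydroperoxide, CC(C)(C)OO; triisopropylsilyl trifluoromethanesulfonate, CC(C)[Si](OS(=O)(=O)C(F)(F)F)(C(C)C)C(C)C
Why: Julia oxidation of the lithium acetylide by lithium tert-butyl peroxide to the ynolate and O-silylation by the bulky silyl triflate (bulk disfavours C-silylation to a silylketene), with an amide base that does not attack the aryl iodide.

Step 7
Reactants: 13 isobutyryl chloride; 14 ethoxyacetylene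
Product: 16 3-ethoxy-4,4-dimethylcyclobut-2-en-1-one, via dimethylketene 15 (not isolated)
Conditions: Et3N, Et2O–hexanes, 0 °C → rt
Reagents that add atoms: none
Why: Dehydrochlorination to the ketene and in-situ ketene–ynol ether [2+2] cycloaddition, in which the nucleophilic terminal alkyne carbon bonds to the ketene carbonyl carbon and so gives the 3-ethoxy-4,4-dimethyl isomer.

Step 8
Reactants: 12 triisopropyl[(3-{3-iodo-2,6-bis(methoxymethoxy)-4-(prenyloxy)phenyl}prop-1-yn-1-yl)oxy]silane; 16 3-ethoxy-4,4-dimethylcyclobut-2-en-1-one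
Product: 20 5-ethoxy-2-({3-iodo-2,6-bis(methoxymethoxy)-4-(prenyloxy)phenyl}methyl)-6,6-dimethyl-3-[(triisopropylsilyl)oxy]cyclohexa-2,4-dien-1-one, via vinylketene 17 (not isolated), via vinylcyclobutenone 18 (not isolated), via dienylketene 19 (not isolated)
Conditions: 16 (1.5 equiv), toluene, 110 °C, sealed tube, argon
Reagents that add atoms: none
Why: Thermal 4π-electrocyclic opening of 16 (cleavage of its C1–C4 bond) gives vinylketene 17, whose ketene C=C undergoes [2+2] cycloaddition with the ynol ether so that the benzyl-bearing alkyne carbon bonds to the ketene carbonyl carbon and the silyloxy carbon to the ketene CH, giving 18. A second 4π opening of 18 gives dienylketene 19, and ring B is closed by thermal disrotatory 6π-electrocyclisation of the ketene carbon onto the (CH3)2C terminus; the opening of 18 is reversible, so only the isomer with the alkenyl group turned towards the ketene is drained. This is the Danheiser cyclobutenone–alkyne annulation in its cyclohexadienone variant, known for 4,4-disubstituted cyclobutenones and for silyl ynol ethers. Because the closing terminus is quaternary, the ring cannot tautomerise to a phenol and stays a cyclohexa-2,4-dienone; no stereocentre is formed. The selectivity needed is regiochemical and is secured by the polarisation of the ynol ether (nucleophilic carbon remote from oxygen, electrophilic ketene carbonyl carbon), which places the CH2Ar group next to the ring ketone and the silyloxy carbon next to the ring CH. Aryl iodide, MOM ethers and the aryl prenyl ether should be inert at this temperature, which lies below that of an aromatic Claisen rearrangement.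

Step 9
Reactants: 20 5-ethoxy-2-({3-iodo-2,6-bis(methoxymethoxy)-4-(prenyloxy)phenyl}methyl)-6,6-dimethyl-3-[(triisopropylsilyl)oxy]cyclohexa-2,4-dien-1-one; 21 tributyl(phenyl)stannane
Product: 22 2-({3-benzoyl-2,6-bis(methoxymethoxy)-4-(prenyloxy)phenyl}methyl)-5-ethoxy-6,6-dimethyl-3-[(triisopropylsilyl)oxy]cyclohexa-2,4-dien-1-one
Conditions: CO (5 bar), PdCl2(PPh3)2 (5 mol %), toluene, 90 °C
Reagents that add atoms: carbon monoxide, [C-]#[O+]
Why: Carbonylative Stille coupling (oxidative addition of zerovalent palladium into the C–I bond, CO insertion, transmetalation from tin, reductive elimination) under neutral, base-free conditions that keep both enol ethers and the MOM groups, with CO insertion at the hindered aryl–palladium bond expected to outrun 5-exo insertion of the trisubstituted prenyl alkene.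

Step 10
Reactants: 22 2-({3-benzoyl-2,6-bis(methoxymethoxy)-4-(prenyloxy)phenyl}methyl)-5-ethoxy-6,6-dimethyl-3-[(triisopropylsilyl)oxy]cyclohexa-2,4-dien-1-one
Product: 23 4-({3-benzoyl-2,6-bis(methoxymethoxy)-4-(prenyloxy)phenyl}methyl)-3,5-dihydroxy-6,6-dimethylcyclohexa-2,4-dien-1-one (enol form of the 1,3,5-trione)
Conditions: 1 M aq HCl, THF, 0 °C → rt
Reagents that add atoms: water, O
Why: Acid hydrolysis of the silyl enol ether and of the vinylogous ethyl ester through C-protonation at the ring CH flanked by two oxygenated carbons, under cold dilute aqueous acid that aryl MOM ethers and the aryl prenyl ether should withstand.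

Step 11
Reactants: 23 4-({3-benzoyl-2,6-bis(methoxymethoxy)-4-(prenyloxy)phenyl}methyl)-3,5-dihydroxy-6,6-dimethylcyclohexa-2,4-dien-1-one; 13 isobutyryl chloride
Product: 25 4-({3-benzoyl-2,6-bis(methoxymethoxy)-4-(prenyloxy)phenyl}methyl)-3,5-dihydroxy-6,6-dimethyl-2-(2-methylpropanoyl)cyclohexa-2,4-dien-1-one, via enol isobutyrate 24 (not isolated)
Conditions: 13 (1.1 equiv), Et3N, CH2Cl2, 0 °C; then DMAP (0.2 equiv), rt
Reagents that add atoms: none
Why: O-acylation of the vinylogous acid followed by DMAP-catalysed enol ester to C-acyl rearrangement (acyl migration of 1,3-dione enol esters) onto the only ring B carbon that still bears hydrogen, the chelated enolised triketone being the thermodynamic sink while the ring A phenols stay masked.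

Step 12
Reactants: 25 4-({3-benzoyl-2,6-bis(methoxymethoxy)-4-(prenyloxy)phenyl}methyl)-3,5-dihydroxy-6,6-dimethyl-2-(2-methylpropanoyl)cyclohexa-2,4-dien-1-one
Product: 27 sarothralin, via silyl ether 26 (not isolated)
Conditions: TMSOTf (6 equiv), 2,2′-bipyridyl (8 equiv), MeCN, 0 °C → rt; then H2O, rt
Reagents that add atoms: none
Why: Non-protic cleavage of aryl MOM ethers by silyl triflate and 2,2′-bipyridyl, which exchanges each MOM group for a silyl group (the two enols are silylated as well) before water frees all four hydroxyls, so the acid-labile aryl prenyl ether never meets a strong protic acid.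

Compound list
1 | phloroglucinol (benzene-1,3,5-triol) | Oc1cc(O)cc(O)c1 | starting material
2 | 3,5-bis(methoxymethoxy)phenol | COCOc1cc(O)cc(OCOC)c1 | intermediate
3 | prenyl bromide (1-bromo-3-methylbut-2-ene) | CC(C)=CCBr | starting material
4 | 1,3-bis(methoxymethoxy)-5-[(3-methylbut-2-en-1-yl)oxy]benzene | COCOc1cc(OCC=C(C)C)cc(OCOC)c1 | intermediate
5 | 3-bromo-1-(trimethylsilyl)prop-1-yne | C[Si](C)(C)C#CCBr | starting material
6 | {2,6-bis(methoxymethoxy)-4-[(3-methylbut-2-en-1-yl)oxy]phenyl}lithium | [Li]c1c(OCOC)cc(OCC=C(C)C)cc1OCOC | intermediate (not isolated)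
7 | (3-{2,6-bis(methoxymethoxy)-4-[(3-methylbut-2-en-1-yl)oxy]phenyl}prop-1-yn-1-yl)trimethylsilane | C[Si](C)(C)C#CCc1c(OCOC)cc(OCC=C(C)C)cc1OCOC | intermediate
8 | (3-{3-iodo-2,6-bis(methoxymethoxy)-4-[(3-methylbut-2-en-1-yl)oxy]phenyl}prop-1-yn-1-yl)trimethylsilane | C[Si](C)(C)C#CCc1c(OCOC)cc(OCC=C(C)C)c(I)c1OCOC | intermediate
9 | 3-{3-iodo-2,6-bis(methoxymethoxy)-4-[(3-methylbut-2-en-1-yl)oxy]phenyl}prop-1-yne | C#CCc1c(OCOC)cc(OCC=C(C)C)c(I)c1OCOC | intermediate
10 | lithium acetylide of 9 | [Li]C#CCc1c(OCOC)cc(OCC=C(C)C)c(I)c1OCOC | intermediate (not isolated)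
11 | lithium ynolate, lithium 3-{3-iodo-2,6-bis(methoxymethoxy)-4-[(3-methylbut-2-en-1-yl)oxy]phenyl}prop-1-yn-1-olate | [Li]OC#CCc1c(OCOC)cc(OCC=C(C)C)c(I)c1OCOC | intermediate (not isolated)
12 | triisopropyl[(3-{3-iodo-2,6-bis(methoxymethoxy)-4-[(3-methylbut-2-en-1-yl)oxy]phenyl}prop-1-yn-1-yl)oxy]silane | CC(C)[Si](OC#CCc1c(OCOC)cc(OCC=C(C)C)c(I)c1OCOC)(C(C)C)C(C)C | intermediate
13 | isobutyryl chloride (2-methylpropanoyl chloride) | CC(C)C(Cl)=O | starting material
14 | ethoxyacetylene (ethoxyethyne) | CCOC#C | starting material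
15 | dimethylketene | CC(C)=C=O | intermediate (not isolated)
16 | 3-ethoxy-4,4-dimethylcyclobut-2-en-1-one | CCOC1=CC(=O)C1(C)C | intermediate
17 | vinylketene, 3-ethoxy-4-methylpenta-1,3-dien-1-one | CCOC(C=C=O)=C(C)C | intermediate (not isolated)
18 | vinylcyclobutenone, 4-(1-ethoxy-2-methylprop-1-en-1-yl)-2-({3-iodo-2,6-bis(methoxymethoxy)-4-[(3-methylbut-2-en-1-yl)oxy]phenyl}methyl)-3-[(triisopropylsilyl)oxy]cyclobut-2-en-1-one (racemic) | CCOC(=C(C)C)C1C(=O)C(Cc2c(OCOC)cc(OCC=C(C)C)c(I)c2OCOC)=C1O[Si](C(C)C)(C(C)C)C(C)C | intermediate (not isolated)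
19 | dienylketene, (3E)-5-ethoxy-2-({3-iodo-2,6-bis(methoxymethoxy)-4-[(3-methylbut-2-en-1-yl)oxy]phenyl}methyl)-6-methyl-3-[(triisopropylsilyl)oxy]hepta-1,3,5-trien-1-one | CCOC(=C(C)C)\C=C(O[Si](C(C)C)(C(C)C)C(C)C)/C(Cc1c(OCOC)cc(OCC=C(C)C)c(I)c1OCOC)=C=O | intermediate (not isolated)
20 | 5-ethoxy-2-({3-iodo-2,6-bis(methoxymethoxy)-4-[(3-methylbut-2-en-1-yl)oxy]phenyl}methyl)-6,6-dimethyl-3-[(triisopropylsilyl)oxy]cyclohexa-2,4-dien-1-one | CCOC1=CC(O[Si](C(C)C)(C(C)C)C(C)C)=C(Cc2c(OCOC)cc(OCC=C(C)C)c(I)c2OCOC)C(=O)C1(C)C | intermediate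
21 | tributyl(phenyl)stannane | CCCC[Sn](CCCC)(CCCC)c1ccccc1 | starting material
22 | 2-({3-benzoyl-2,6-bis(methoxymethoxy)-4-[(3-methylbut-2-en-1-yl)oxy]phenyl}methyl)-5-ethoxy-6,6-dimethyl-3-[(triisopropylsilyl)oxy]cyclohexa-2,4-dien-1-one | CCOC1=CC(O[Si](C(C)C)(C(C)C)C(C)C)=C(Cc2c(OCOC)cc(OCC=C(C)C)c(C(=O)c3ccccc3)c2OCOC)C(=O)C1(C)C | intermediate
23 | 4-({3-benzoyl-2,6-bis(methoxymethoxy)-4-[(3-methylbut-2-en-1-yl)oxy]phenyl}methyl)-3,5-dihydroxy-6,6-dimethylcyclohexa-2,4-dien-1-one | CC1(C)C(O)=C(Cc2c(OCOC)cc(OCC=C(C)C)c(C(=O)c3ccccc3)c2OCOC)C(O)=CC1=O | intermediate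
24 | enol isobutyrate, 4-({3-benzoyl-2,6-bis(methoxymethoxy)-4-[(3-methylbut-2-en-1-yl)oxy]phenyl}methyl)-3-hydroxy-6,6-dimethyl-5-oxocyclohexa-1,3-dien-1-yl 2-methylpropanoate | CC(C)C(=O)OC1=CC(O)=C(Cc2c(OCOC)cc(OCC=C(C)C)c(C(=O)c3ccccc3)c2OCOC)C(=O)C1(C)C | intermediate (not isolated)
25 | 4-({3-benzoyl-2,6-bis(methoxymethoxy)-4-[(3-methylbut-2-en-1-yl)oxy]phenyl}methyl)-3,5-dihydroxy-6,6-dimethyl-2-(2-methylpropanoyl)cyclohexa-2,4-dien-1-one | CC(C)C(=O)C1=C(O)C(Cc2c(OCOC)cc(OCC=C(C)C)c(C(=O)c3ccccc3)c2OCOC)=C(O)C(C)(C)C1=O | intermediate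
26 | silyl ether, the tetrakis(trimethylsilyl) ether of sarothralin (both ring A phenols and both ring B enols silylated) | CC(C)C(=O)C1=C(O[Si](C)(C)C)C(Cc2c(O[Si](C)(C)C)cc(OCC=C(C)C)c(C(=O)c3ccccc3)c2O[Si](C)(C)C)=C(O[Si](C)(C)C)C(C)(C)C1=O | intermediate (not isolated)
27 | sarothralin | CC(C)=CCOc1cc(O)c(CC2=C(O)C(C)(C)C(=O)C(C(=O)C(C)C)=C2O)c(O)c1C(=O)c1ccccc1 | target

Total step count: 12.
Longest linear sequence: 11 steps (steps 1–6 and 8–12 from phloroglucinol); step 7 is a one-step side branch.

Steps most likely to fail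

Step 8 (ring B annulation). The donor-substituted gem-dimethylcyclobutenone may open only at a temperature at which the silyl ynol ether is lost, by rearrangement to a silylketene or by oligomerisation with the vinylketene, so that the fragments fail to combine. The fallback exchanges the roles of the two ketene partners and sets out from 12. [2+2] cycloaddition of 12 with dimethylketene 15 (from 13 and Et3N) at room temperature should give 2-({3-iodo-2,6-bis(methoxymethoxy)-4-(prenyloxy)phenyl}methyl)-4,4-dimethyl-3-[(triisopropylsilyl)oxy]cyclobut-2-en-1-one F1, which consumes the fragile ynol ether under mild conditions. Heating F1 with an excess of ethoxyacetylene 14 in toluene at 80–100 °C should give the isomeric dienone 3-ethoxy-4-({3-iodo-2,6-bis(methoxymethoxy)-4-(prenyloxy)phenyl}methyl)-6,6-dimethyl-5-[(triisopropylsilyl)oxy]cyclohexa-2,4-dien-1-one F2. Carbonylative Stille coupling as in step 9 should then give the benzoyl compound F3. Hydrolysis as in step 10 comes back to the route at 23, because both bis-enol ether isomers are ethers of the same 1,3,5-trione.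

Step 9 (carbonylative benzoylation). The neighbouring prenyl alkene may insert into the aryl–palladium bond (5-exo Heck cyclisation), or oxidative addition at the doubly ortho-substituted, electron-rich C–I bond may be sluggish, before CO is taken up. The fallback sets out from 20. Nozaki–Hiyama–Kishi addition to benzaldehyde (CrCl2, NiCl2 cat., DMF, rt) should give the racemic diaryl carbinol 5-ethoxy-2-({3-[hydroxy(phenyl)methyl]-2,6-bis(methoxymethoxy)-4-(prenyloxy)phenyl}methyl)-6,6-dimethyl-3-[(triisopropylsilyl)oxy]cyclohexa-2,4-dien-1-one F4. Oxidation with Dess–Martin periodinane (NaHCO3, CH2Cl2) comes back to the route at 22.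

Step 3 (propargylation). The organocopper may attack the silyl-bearing alkyne terminus (SN2′) and give an allenylsilane in place of the propargyl arene. The fallback sets out from 4 through the same aryllithium 6 and copper catalysis, but alkylates with 2,3-dibromopropene, for which SN2 and SN2′ attack lead to one product, 2-(2-bromoprop-2-en-1-yl)-1,3-bis(methoxymethoxy)-5-(prenyloxy)benzene F5. Dehydrobromination with Bu4NF·3H2O in DMF at 60 °C should give the terminal alkyne 1,3-bis(methoxymethoxy)-5-(prenyloxy)-2-(prop-2-yn-1-yl)benzene F6. Ring iodination with NIS as in step 4 comes back to the route at 9.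

Further compounds
F1 | step 8 | 2-({3-iodo-2,6-bis(methoxymethoxy)-4-[(3-methylbut-2-en-1-yl)oxy]phenyl}methyl)-4,4-dimethyl-3-[(triisopropylsilyl)oxy]cyclobut-2-en-1-one | CC(C)[Si](OC1=C(Cc2c(OCOC)cc(OCC=C(C)C)c(I)c2OCOC)C(=O)C1(C)C)(C(C)C)C(C)C
F2 | step 8 | 3-ethoxy-4-({3-iodo-2,6-bis(methoxymethoxy)-4-[(3-methylbut-2-en-1-yl)oxy]phenyl}methyl)-6,6-dimethyl-5-[(triisopropylsilyl)oxy]cyclohexa-2,4-dien-1-one | CCOC1=CC(=O)C(C)(C)C(O[Si](C(C)C)(C(C)C)C(C)C)=C1Cc1c(OCOC)cc(OCC=C(C)C)c(I)c1OCOC
F3 | step 8 | 4-({3-benzoyl-2,6-bis(methoxymethoxy)-4-[(3-methylbut-2-en-1-yl)oxy]phenyl}methyl)-3-ethoxy-6,6-dimethyl-5-[(triisopropylsilyl)oxy]cyclohexa-2,4-dien-1-one | CCOC1=CC(=O)C(C)(C)C(O[Si](C(C)C)(C(C)C)C(C)C)=C1Cc1c(OCOC)cc(OCC=C(C)C)c(C(=O)c2ccccc2)c1OCOC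
F4 | step 9 | 5-ethoxy-2-({3-[hydroxy(phenyl)methyl]-2,6-bis(methoxymethoxy)-4-[(3-methylbut-2-en-1-yl)oxy]phenyl}methyl)-6,6-dimethyl-3-[(triisopropylsilyl)oxy]cyclohexa-2,4-dien-1-one (racemic) | CCOC1=CC(O[Si](C(C)C)(C(C)C)C(C)C)=C(Cc2c(OCOC)cc(OCC=C(C)C)c(C(O)c3ccccc3)c2OCOC)C(=O)C1(C)C
F5 | step 3 | 2-(2-bromoprop-2-en-1-yl)-1,3-bis(methoxymethoxy)-5-[(3-methylbut-2-en-1-yl)oxy]benzene | COCOc1cc(OCC=C(C)C)cc(OCOC)c1CC(Br)=C
F6 | step 3 | 1,3-bis(methoxymethoxy)-5-[(3-methylbut-2-en-1-yl)oxy]-2-(prop-2-yn-1-yl)benzene | C#CCc1c(OCOC)cc(OCC=C(C)C)cc1OCOC
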